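(The data are calculated for substances that don't exist.)

If the flask of 16 mM starting material and 12.8 mM coupling partner is to be stopped with the most adduct in it, the target reading is the one to watch beside the adduct reading.

| flask | starting material | coupling partner | remark | time |
|---|---|---|---|---|
| dawn | 8 mM | 12.8 mM | run made earlier |  |
| autumn | 12 mM | 12.8 mM | run made earlier |  |
| dusk | 16 mM | 26 mM | run made earlier |  |
| flask | 16 mM | 12.8 mM |  | 6.0 min |

- dawn (time / min: adduct / %, target / %): 0.167: 17, 1; 0.250: 21, 3; 0.667: 20, 6; 1.50: 20, 11; 4.00: 18, 22
- autumn (time / min: adduct / %, target / %): 0.167: 15, 1; 0.250: 19, 2; 0.667: 20, 4; 1.50: 19, 9; 4.00: 16, 17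
- dusk (time / min: adduct / %, target / %): 0.167: 26, 1; 0.250: 34, 2; 0.667: 33, 7; 1.50: 27, 14; 4.00: 24, 28

(each reading ± 1.5 percentage points)



1. time, not beyond 6.0 min, at which the flask holds most adduct
2. the amount of adduct, in percent of the starting material charged, at that time
3. earliest time at which at least nineteen twentieths of that best amount are there, in min
4. latest time at which they still are, in min

In the dawn, autumn and dusk runs adduct stands near its top between 0.250 min and 0.667 min. At 0.667 min, counting each target as having used one starting material and one coupling partner, the free concentrations give 0.0252 mM⁻¹, 0.0265 mM⁻¹ and 0.0281 mM⁻¹, with mean 0.0266 mM⁻¹. This is the plateau quotient, c(adduct) over c(starting material) times c(coupling partner), a reading of the equilibrium constant of the addition.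

The reckoning here builds the flask up in steps. With the addition by itself, that quotient gives 3.24 mM adduct, 20.2% of the starting material charged. Next comes the drain: target at 1.50 min over adduct at that reading, per minute, averages 0.343 min⁻¹, a lifetime of 2.92 min. By 0.459 min, the middle of those readings, this reckoning puts 0.510 mM target in the flask, and charges short by that amount put the plateau at 3.05 mM, or 19.1%. Last comes the window: its lower level, as the question sets it from that plateau, is 2.90 mM, which the falling plateau reaches once target stands at 0.931 mM. At the drain rate on that adduct this takes 0.936 min, a third of a lifetime.

The forecast gives 18.3% at 0.5 min, open from 0.3 min to 1.3 min. Its ground: “this looks like a fast reversible addition followed by slow drain to target”. The reckoning here shuts the window earlier than the forecast does.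

The flask gives 19.1% at 0.443 min, with the window open from 0.250 min to 0.969 min.

    adduct ⇌ target (K = 1.50, k = 0.00720 s⁻¹)
    starting material + coupling partner ⇌ adduct (K = 28.0 M⁻¹, k = 2.70 M⁻¹ s⁻¹)

In the flask the addition ran first: half its turnover was done by 0.156 min, and at 0.443 min adduct stood at 19.1% beside target 2.78%. Adduct to target then ran on with free starting material and coupling partner present, and at 6.00 min the flask held starting material 67.2%, coupling partner 59.0% of its own charge, adduct 14.1%, target 18.7%, and a quotient of 0.0278 mM⁻¹. For a second flask, the same but with 51 mM coupling partner, the quotient without target gives 53.1%, and its best stood at 49.9%.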